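## Retrosynthetic overview

1. The target is cut last at the C4–C5' bond: acid opening of a (6aR,11aR)-8,9-dimethoxypterocarpan 3-pivalate (a latent C4 cation) and Friedel–Crafts capture by (R)-vestitol 7-pivalate anti to ring B, then ester removal.
2. (R)-Vestitol 7-pivalate comes from hydrogenolysis of the benzylic C–O bond of (6aR,11aR)-medicarpin 3-pivalate.
3. Both pterocarpans come from the key aryl C–O bond (O11–C10a): the C4 hydroxyl of a (3R,4R)-cis-isoflavan-4-ol displaces the 2'-methoxy group by photoredox ipso-substitution. This oxygen ends as the 2'-OH of each half.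
4. The cis-isoflavan-4-ols come from asymmetric transfer hydrogenation (dynamic kinetic resolution) of 7-pivaloyloxy-2'-methoxyisoflavones, made from resorcinol, a (polymethoxyphenyl)acetic acid and DMF.
5. Ring order: pyranone ring of the chromone, reduction to the chroman-4-ol, dihydrofuran ring by C–O closure, then reopening of that ring (by H2 in one half, by the arene nucleophile in the other).

Assumption: (2,4,5-trimethoxyphenyl)acetic acid is bought; the descriptors read from the SMILES are 3R,4S (3,4-trans) for the 4-arylisoflavan unit and 3R for the vestitol unit.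

## Route

Step 1
Reactants: 1 resorcinol; 2 (2,4-dimethoxyphenyl)acetic acid
Product: 4 7-hydroxy-3-(2,4-dimethoxyphenyl)-4H-chromen-4-one, via deoxybenzoin 3 (not isolated)
Conditions: BF3·OEt2, 85 °C; then DMF, MsCl, 70 °C
Reagents that add atoms: N,N-dimethylformamide CN(C)C=O
Why: Friedel–Crafts C-acylation of resorcinol at C4 gives the deoxybenzoin, whose methylene is formylated by the DMF/MsCl Vilsmeier reagent and closed by the ortho-hydroxyl (one-pot deoxybenzoin isoflavone synthesis); no stereocentre is formed.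

Step 2
Reactants: 4 7-hydroxy-3-(2,4-dimethoxyphenyl)-4H-chromen-4-one
Product: 5 3-(2,4-dimethoxyphenyl)-4-oxo-4H-chromen-7-yl pivalate
Conditions: PivCl, Et3N, DMAP (cat.), CH2Cl2, 0 to 25 °C
Reagents that add atoms: pivaloyl chloride CC(C)(C)C(=O)Cl
Why: Simple O-acylation of the only hydroxyl; the ester keeps the chromone electrophilic for hydride transfer and later keeps ring A electron-poor and the C4 carbinol less acid-labile.

Step 3
Reactants: 5 3-(2,4-dimethoxyphenyl)-4-oxo-4H-chromen-7-yl pivalate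
Product: 7 (3R,4R)-3-(2,4-dimethoxyphenyl)-4-hydroxychroman-7-yl pivalate, via racemic isoflavanone pivalate 6 (not isolated)
Conditions: RuCl[(R,R)-TsDPEN](p-cymene) (2 mol %), HCO2H/Et3N (5:2), EtOAc, 40 °C
Reagents that add atoms: none
Why: Noyori–Ikariya asymmetric transfer hydrogenation cascade: conjugate reduction gives the isoflavanone, which racemises at C3 under the amine, and dynamic kinetic resolution in the carbonyl reduction gives the 3,4-cis alcohol; the (R,R) catalyst sets 4R by the facial rule that gives (R)-1-phenylethanol, and 3R follows because hydride adds anti to the aryl group.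

Step 4
Reactants: 7 (3R,4R)-3-(2,4-dimethoxyphenyl)-4-hydroxychroman-7-yl pivalate
Product: 8 (6aR,11aR)-9-methoxy-6a,11a-dihydro-6H-benzofuro[3,2-c]chromen-3-yl pivalate
Conditions: 9-mesityl-3,6-di-tert-butyl-10-phenylacridinium tetrafluoroborate (5 mol %), 456 nm LEDs, DCE/TFE (1:1), N2, 25 °C
Reagents that add atoms: none
Why: Proposed new method: the excited acridinium (about +2.1 V) oxidises the dimethoxyaryl ring B to its radical cation, the cis C4 hydroxyl adds 5-exo to the methoxy-bearing ipso carbon C2', proton transfer and loss of methanol give the pterocarpan radical cation, and the acridine radical reduces it, so the dihydrofuran ring closes redox-neutrally with both stereocentres retained (no oxidant, hence no ketone formation; the pivalate keeps ring A out of the redox chemistry; attack at C6'–H is unproductive without an oxidant); the closest known reaction type is cation-radical-accelerated nucleophilic aromatic substitution of methoxyarenes by azoles and amines under acridinium photoredox catalysis.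

Step 5
Reactants: 8 (6aR,11aR)-9-methoxy-6a,11a-dihydro-6H-benzofuro[3,2-c]chromen-3-yl pivalate
Product: 9 (3R)-3-(2-hydroxy-4-methoxyphenyl)chroman-7-yl pivalate
Conditions: H2 (1 atm), Pd/C (10 wt %), EtOAc/AcOH (9:1), 25 °C
Reagents that add atoms: none
Why: Catalytic hydrogenolysis of the benzylic aryl ether C11a–O bond opens the dihydrofuran ring to the 2'-hydroxyisoflavan (the known medicarpin-to-vestitol reaction); C6a is untouched and becomes the 3R centre, and the aryl pivalate is inert.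

Step 6
Reactants: 1 resorcinol; 10 (2,4,5-trimethoxyphenyl)acetic acid
Product: 12 7-hydroxy-3-(2,4,5-trimethoxyphenyl)-4H-chromen-4-one, via deoxybenzoin 11 (not isolated)
Conditions: BF3·OEt2, 85 °C; then DMF, MsCl, 70 °C
Reagents that add atoms: N,N-dimethylformamide CN(C)C=O
Why: Same one-pot Friedel–Crafts acylation and Vilsmeier formylation/ring closure as step 1; no stereocentre is formed.

Step 7
Reactants: 12 7-hydroxy-3-(2,4,5-trimethoxyphenyl)-4H-chromen-4-one
Product: 13 4-oxo-3-(2,4,5-trimethoxyphenyl)-4H-chromen-7-yl pivalate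
Conditions: PivCl, Et3N, DMAP (cat.), CH2Cl2, 0 to 25 °C
Reagents that add atoms: pivaloyl chloride CC(C)(C)C(=O)Cl
Why: O-acylation of the only hydroxyl, as in step 2.

Step 8
Reactants: 13 4-oxo-3-(2,4,5-trimethoxyphenyl)-4H-chromen-7-yl pivalate
Product: 15 (3R,4R)-4-hydroxy-3-(2,4,5-trimethoxyphenyl)chroman-7-yl pivalate, via racemic isoflavanone pivalate 14 (not isolated)
Conditions: RuCl[(R,R)-TsDPEN](p-cymene) (2 mol %), HCO2H/Et3N (5:2), EtOAc, 40 °C
Reagents that add atoms: none
Why: Same Noyori–Ikariya transfer hydrogenation cascade with dynamic kinetic resolution as step 3, giving the 3,4-cis (3R,4R) alcohol with the (R,R) catalyst.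

Step 9
Reactants: 15 (3R,4R)-4-hydroxy-3-(2,4,5-trimethoxyphenyl)chroman-7-yl pivalate
Product: 16 (6aR,11aR)-8,9-dimethoxy-6a,11a-dihydro-6H-benzofuro[3,2-c]chromen-3-yl pivalate
Conditions: 9-mesityl-3,6-di-tert-butyl-10-phenylacridinium tetrafluoroborate (5 mol %), 456 nm LEDs, DCE/TFE (1:1), N2, 25 °C
Reagents that add atoms: none
Why: Proposed new method: same photoredox ipso-substitution as step 4, here on the more easily oxidised 1,2,4-trimethoxyaryl radical cation, whose ipso carbon C2' is para to the 5'-methoxy group so that the adduct radical is alkoxy-stabilised before methanol is lost and the acridine radical closes the cycle, with both stereocentres retained; the closest known reaction type is cation-radical-accelerated nucleophilic aromatic substitution of methoxyarenes under acridinium photoredox catalysis.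

Step 10
Reactants: 16 (6aR,11aR)-8,9-dimethoxy-6a,11a-dihydro-6H-benzofuro[3,2-c]chromen-3-yl pivalate; 9 (3R)-3-(2-hydroxy-4-methoxyphenyl)chroman-7-yl pivalate
Product: 18 (3R,4S)-3-(2-hydroxy-4,5-dimethoxyphenyl)-4-{4-hydroxy-5-[(3R)-7-hydroxychroman-3-yl]-2-methoxyphenyl}chroman-7-ol, via coupled bis-pivalate 17 (not isolated)
Conditions: 9 (1.5 equiv), TfOH (10 mol %), HFIP/CH2Cl2 (1:4), −20 to 0 °C; then K2CO3, MeOH, Ar, 25 °C
Reagents that add atoms: none
Why: Acid ionises the benzylic aryl ether of 16 (pterocarpan as latent 2-alkoxybenzylic cation, a known entry to 4-arylisoflavans), and the Friedel–Crafts alkylation takes place at C5' of 9 (para to its only free hydroxyl, both rings A being pivalate-deactivated) from the face anti to ring B, which sets C4 as S (3,4-trans) under control of the 3R centre; base methanolysis then frees both 7-hydroxyls.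

## Compound list

1 | resorcinol | Oc1cccc(O)c1 | starting material
2 | (2,4-dimethoxyphenyl)acetic acid | COc1ccc(CC(=O)O)c(OC)c1 | starting material
3 | 1-(2,4-dihydroxyphenyl)-2-(2,4-dimethoxyphenyl)ethan-1-one (deoxybenzoin, not isolated) | COc1ccc(CC(=O)c2ccc(O)cc2O)c(OC)c1 | intermediate
4 | 7-hydroxy-3-(2,4-dimethoxyphenyl)-4H-chromen-4-one | COc1ccc(C2=COc3cc(O)ccc3C2=O)c(OC)c1 | intermediate
5 | 3-(2,4-dimethoxyphenyl)-4-oxo-4H-chromen-7-yl pivalate | COc1ccc(C2=COc3cc(OC(=O)C(C)(C)C)ccc3C2=O)c(OC)c1 | intermediate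
6 | racemic 3-(2,4-dimethoxyphenyl)-4-oxochroman-7-yl pivalate (not isolated) | COc1ccc(C2COc3cc(OC(=O)C(C)(C)C)ccc3C2=O)c(OC)c1 | intermediate
7 | (3R,4R)-3-(2,4-dimethoxyphenyl)-4-hydroxychroman-7-yl pivalate (3,4-cis) | COc1ccc([C@@H]2COc3cc(OC(=O)C(C)(C)C)ccc3[C@@H]2O)c(OC)c1 | intermediate
8 | (6aR,11aR)-9-methoxy-6a,11a-dihydro-6H-benzofuro[3,2-c]chromen-3-yl pivalate (medicarpin 3-O-pivalate) | COc1ccc([C@@H]2COc3cc(OC(=O)C(C)(C)C)ccc3[C@@H]2O4)c4c1 | intermediate
9 | (3R)-3-(2-hydroxy-4-methoxyphenyl)chroman-7-yl pivalate ((R)-vestitol 7-O-pivalate) | COc1ccc([C@@H]2COc3cc(OC(=O)C(C)(C)C)ccc3C2)c(O)c1 | intermediate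
10 | (2,4,5-trimethoxyphenyl)acetic acid | COc1cc(OC)c(CC(=O)O)cc1OC | starting material
11 | 1-(2,4-dihydroxyphenyl)-2-(2,4,5-trimethoxyphenyl)ethan-1-one (deoxybenzoin, not isolated) | COc1cc(OC)c(CC(=O)c2ccc(O)cc2O)cc1OC | intermediate
12 | 7-hydroxy-3-(2,4,5-trimethoxyphenyl)-4H-chromen-4-one | COc1cc(OC)c(C2=COc3cc(O)ccc3C2=O)cc1OC | intermediate
13 | 4-oxo-3-(2,4,5-trimethoxyphenyl)-4H-chromen-7-yl pivalate | COc1cc(OC)c(C2=COc3cc(OC(=O)C(C)(C)C)ccc3C2=O)cc1OC | intermediate
14 | racemic 4-oxo-3-(2,4,5-trimethoxyphenyl)chroman-7-yl pivalate (not isolated) | COc1cc(OC)c(C2COc3cc(OC(=O)C(C)(C)C)ccc3C2=O)cc1OC | intermediate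
15 | (3R,4R)-4-hydroxy-3-(2,4,5-trimethoxyphenyl)chroman-7-yl pivalate (3,4-cis) | COc1cc(OC)c([C@@H]2COc3cc(OC(=O)C(C)(C)C)ccc3[C@@H]2O)cc1OC | intermediate
16 | (6aR,11aR)-8,9-dimethoxy-6a,11a-dihydro-6H-benzofuro[3,2-c]chromen-3-yl pivalate | COc1cc4c([C@@H]2COc3cc(OC(=O)C(C)(C)C)ccc3[C@@H]2O4)cc1OC | intermediate
17 | (3R,4S)-3-(2-hydroxy-4,5-dimethoxyphenyl)-4-{4-hydroxy-2-methoxy-5-[(3R)-7-(pivaloyloxy)chroman-3-yl]phenyl}chroman-7-yl pivalate (not isolated) | COc1cc(O)c([C@@H]2COc3cc(OC(=O)C(C)(C)C)ccc3[C@H]2c2cc([C@@H]3COc4cc(OC(=O)C(C)(C)C)ccc4C3)c(O)cc2OC)cc1OC | intermediate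
18 | (3R,4S)-3-(2-hydroxy-4,5-dimethoxyphenyl)-4-{4-hydroxy-5-[(3R)-7-hydroxychroman-3-yl]-2-methoxyphenyl}chroman-7-ol (CNP0217096.1) | COc1cc(O)c([C@@H]2COc3cc(O)ccc3[C@H]2c2cc([C@@H]3COc4cc(O)ccc4C3)c(O)cc2OC)cc1OC | target

## Step count and risks

Total steps: 10. Longest linear sequence: 6 (steps 1, 2, 3, 4, 5, 10).

Three steps most likely to fail:

Step 4 (new photoredox C–O closure on the dimethoxyaryl ring). Ring B of 7 is the harder ring to oxidise and its ipso carbon has no para-methoxy group. The radical cation may instead lose a benzylic proton or fragment at C3–C4. The fallback sets out from 1 and comes back at 8, using a pre-installed bromide and known cross-coupling. Resorcinol 1 is acylated with bought (2-bromo-4-methoxyphenyl)acetic acid (COc1ccc(CC(=O)O)c(Br)c1) to 2-(2-bromo-4-methoxyphenyl)-1-(2,4-dihydroxyphenyl)ethan-1-one F1, which is closed in the same pot with DMF/MsCl to 3-(2-bromo-4-methoxyphenyl)-7-hydroxy-4H-chromen-4-one F2. Pivaloylation gives 3-(2-bromo-4-methoxyphenyl)-4-oxo-4H-chromen-7-yl pivalate F3. The transfer hydrogenation of step 3 passes through racemic 3-(2-bromo-4-methoxyphenyl)-4-oxochroman-7-yl pivalate F4 to (3R,4R)-3-(2-bromo-4-methoxyphenyl)-4-hydroxychroman-7-yl pivalate F5. The known palladium-catalysed intramolecular etherification of a secondary alcohol with an aryl bromide (Pd(OAc)2, 2-(di-tert-butylphosphino)-1,1'-binaphthyl, Cs2CO3, toluene, 80 °C) then closes the dihydrofuran ring with retention and gives 8.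

Step 9 (the same new closure on the trimethoxyaryl ring). The electron-rich product may be over-oxidised, or its radical cation may cleave at the benzylic C11a–O bond. The fallback sets out from 1 and comes back at 16 by the same known chemistry. Resorcinol 1 and bought (2-bromo-4,5-dimethoxyphenyl)acetic acid (COc1cc(Br)c(CC(=O)O)cc1OC) give 2-(2-bromo-4,5-dimethoxyphenyl)-1-(2,4-dihydroxyphenyl)ethan-1-one F6 and, in the same pot, 3-(2-bromo-4,5-dimethoxyphenyl)-7-hydroxy-4H-chromen-4-one F7. Pivaloylation gives 3-(2-bromo-4,5-dimethoxyphenyl)-4-oxo-4H-chromen-7-yl pivalate F8. Transfer hydrogenation passes through racemic 3-(2-bromo-4,5-dimethoxyphenyl)-4-oxochroman-7-yl pivalate F9 to (3R,4R)-3-(2-bromo-4,5-dimethoxyphenyl)-4-hydroxychroman-7-yl pivalate F10. The same Pd(OAc)2/2-(di-tert-butylphosphino)-1,1'-binaphthyl/Cs2CO3 etherification closes the ring to 16.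

Step 10 (union of the halves). The pivalate-bearing cation is only moderately stabilised; loss of H-3 would give the isoflav-3-ene and scramble C3, and attack at C3' of 9 or O-alkylation could compete. The fallback sets out from 16 and comes back at 18, replacing the cationic opening by a quinone-methide 1,6-addition. Methanolysis of 16 (K2CO3, MeOH) gives (6aR,11aR)-8,9-dimethoxy-6a,11a-dihydro-6H-benzofuro[3,2-c]chromen-3-ol F11. In HFIP with diphenyl phosphate (10 mol %) at 0 to 25 °C the free para-hydroxyl lets the ring open under much milder acid to the neutral (3R)-3-(2-hydroxy-4,5-dimethoxyphenyl)-2,3-dihydro-7H-chromen-7-one F12 (para-quinone methide, not isolated). This is trapped anti to ring B by C5' of 9 (3 equiv) to give (3R)-3-{2-hydroxy-5-[(3R,4S)-7-hydroxy-3-(2-hydroxy-4,5-dimethoxyphenyl)chroman-4-yl]-4-methoxyphenyl}chroman-7-yl pivalate F13. Methanolysis of F13 (K2CO3, MeOH) gives 18.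

Further compounds

F1 | step 4 | 2-(2-bromo-4-methoxyphenyl)-1-(2,4-dihydroxyphenyl)ethan-1-one | COc1ccc(CC(=O)c2ccc(O)cc2O)c(Br)c1
F2 | step 4 | 3-(2-bromo-4-methoxyphenyl)-7-hydroxy-4H-chromen-4-one | COc1ccc(C2=COc3cc(O)ccc3C2=O)c(Br)c1
F3 | step 4 | 3-(2-bromo-4-methoxyphenyl)-4-oxo-4H-chromen-7-yl pivalate | COc1ccc(C2=COc3cc(OC(=O)C(C)(C)C)ccc3C2=O)c(Br)c1
F4 | step 4 | racemic 3-(2-bromo-4-methoxyphenyl)-4-oxochroman-7-yl pivalate | COc1ccc(C2COc3cc(OC(=O)C(C)(C)C)ccc3C2=O)c(Br)c1
F5 | step 4 | (3R,4R)-3-(2-bromo-4-methoxyphenyl)-4-hydroxychroman-7-yl pivalate | COc1ccc([C@@H]2COc3cc(OC(=O)C(C)(C)C)ccc3[C@@H]2O)c(Br)c1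
F6 | step 9 | 2-(2-bromo-4,5-dimethoxyphenyl)-1-(2,4-dihydroxyphenyl)ethan-1-one | COc1cc(Br)c(CC(=O)c2ccc(O)cc2O)cc1OC
F7 | step 9 | 3-(2-bromo-4,5-dimethoxyphenyl)-7-hydroxy-4H-chromen-4-one | COc1cc(Br)c(C2=COc3cc(O)ccc3C2=O)cc1OC
F8 | step 9 | 3-(2-bromo-4,5-dimethoxyphenyl)-4-oxo-4H-chromen-7-yl pivalate | COc1cc(Br)c(C2=COc3cc(OC(=O)C(C)(C)C)ccc3C2=O)cc1OC
F9 | step 9 | racemic 3-(2-bromo-4,5-dimethoxyphenyl)-4-oxochroman-7-yl pivalate | COc1cc(Br)c(C2COc3cc(OC(=O)C(C)(C)C)ccc3C2=O)cc1OC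
F10 | step 9 | (3R,4R)-3-(2-bromo-4,5-dimethoxyphenyl)-4-hydroxychroman-7-yl pivalate | COc1cc(Br)c([C@@H]2COc3cc(OC(=O)C(C)(C)C)ccc3[C@@H]2O)cc1OC
F11 | step 10 | (6aR,11aR)-8,9-dimethoxy-6a,11a-dihydro-6H-benzofuro[3,2-c]chromen-3-ol | COc1cc4c([C@@H]2COc3cc(O)ccc3[C@@H]2O4)cc1OC
F12 | step 10 | (3R)-3-(2-hydroxy-4,5-dimethoxyphenyl)-2,3-dihydro-7H-chromen-7-one | O=C1C=CC(=C[C@H](c3cc(OC)c(OC)cc3O)CO2)C2=C1
F13 | step 10 | (3R)-3-{2-hydroxy-5-[(3R,4S)-7-hydroxy-3-(2-hydroxy-4,5-dimethoxyphenyl)chroman-4-yl]-4-methoxyphenyl}chroman-7-yl pivalate | COc1cc(O)c([C@@H]2COc3cc(O)ccc3[C@H]2c2cc([C@@H]3COc4cc(OC(=O)C(C)(C)C)ccc4C3)c(O)cc2OC)cc1OC
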